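**Strategy**

Myrtucommulone A is cut at the two bonds from C-3 and C-5 of the acylphloroglucinol core (ring A) to the isopropyl-bearing methines. The feature exploited is the 1,3-relationship of the C-1 ketone oxygen to both flanking phenol oxygens (O-2, O-6) of ring A. Once these carry allyl groups, each oxygen pair can grip a chiral copper Lewis acid, and the only free ortho carbon of each ether is C-3 or C-5. A double enantioselective aromatic Claisen rearrangement of the 4-O-benzyl bis[(E)-4-methylpent-2-enyl] ether therefore makes both aryl–methine bonds and both stereocentres in one operation. The vinyl groups left behind are then built into the two syncarpic acid rings (rings B and C).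

Key step: step 4

Assumption: the enantiomer of the bis(oxazoline) ligand is taken to be the one that delivers the (S,S)-rearrangement product.
Remark: the spatial arrangement at both methines stays the same from the rearrangement product to the target; the descriptor changes from S to R only because the CIP ranking of the substituents changes.
Assumption: methyl 2,2,4-trimethyl-3-oxopentanoate and geometrically pure (E)-4-methylpent-2-enoic acid are taken as catalogue compounds.

**Route**

Step 1
Reactants: 1 phloroisobutyrophenone [2-methyl-1-(2,4,6-trihydroxyphenyl)propan-1-one]; 2 benzyl bromide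
Product: 3 1-[4-(benzyloxy)-2,6-dihydroxyphenyl]-2-methylpropan-1-one
Conditions: BnBr (1.0 equiv), K2CO3 (1.1 equiv), DMF, 0 °C to rt
Reagents that add atoms: benzyl bromide (2), BrCc1ccccc1
Why: Williamson etherification: the C-4 hydroxyl is the most acidic phenol and the only one not tied to the C-1 carbonyl by a hydrogen bond, so one equivalent of base and halide should alkylate it in preference to the two chelated hydroxyls.

Step 2
Reactants: 4 (E)-4-methylpent-2-enoic acid
Product: 5 (E)-4-methylpent-2-en-1-ol
Conditions: LiAlH4 (1.5 equiv), Et2O, 0 °C to rt; aq. NaOH work-up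
Reagents that add atoms: none
Why: Hydride reduction of the carboxylic acid to the primary alcohol; in ether at or below room temperature an alkyl-substituted conjugated double bond is not attacked, so the E geometry is carried into the allylic alcohol.

Step 3
Reactants: 3 1-[4-(benzyloxy)-2,6-dihydroxyphenyl]-2-methylpropan-1-one; 5 (E)-4-methylpent-2-en-1-ol
Product: 6 1-{4-(benzyloxy)-2,6-bis[(E)-4-methylpent-2-enyloxy]phenyl}-2-methylpropan-1-one
Conditions: 5 (2.6 equiv), PPh3 (2.8 equiv), diisopropyl azodicarboxylate (2.8 equiv), THF, 0 °C to 45 °C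
Reagents that add atoms: (E)-4-methylpent-2-en-1-ol (5), CC(C)/C=C/CO
Why: Twofold Mitsunobu etherification: each phenol protonates the phosphine–azodicarboxylate betaine and its phenoxide displaces the primary allylic oxyphosphonium by SN2 at CH2, which keeps the E alkene intact and avoids the C-allylation that phloroglucinol anions can show with allylic halides.

Step 4
Reactants: 6 1-{4-(benzyloxy)-2,6-bis[(E)-4-methylpent-2-enyloxy]phenyl}-2-methylpropan-1-one
Product: 8 1-{4-(benzyloxy)-2,6-dihydroxy-3,5-bis[(3S)-4-methylpent-1-en-3-yl]phenyl}-2-methylpropan-1-one, via mono-rearranged phenol 7 (not isolated)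
Conditions: Cu(OTf)2 (20 mol %), 2,2'-(propane-2,2-diyl)bis(4-tert-butyl-4,5-dihydrooxazole) (22 mol %, the antipode that gives (S,S)-8), 4 Å MS, CH2Cl2, −20 °C to rt
Reagents that add atoms: none
Why: The cationic divalent copper–bis(oxazoline) complex binds the C-1 carbonyl oxygen and one ether oxygen of 6 in a six-membered chelate, which polarises the O–CH2 bond and lets the allyl terminus that carries the isopropyl group bond to the only free ortho carbon (C-3) through a chair-like six-membered [3,3] array; enolisation restores the phenol of 7, after which the catalyst engages the second ether and the same event takes place at C-5. The closest known reaction type is the Lewis acid-catalysed enantioselective aromatic Claisen rearrangement of allyl aryl ethers whose ortho carbonyl group gives two-point binding to a chiral copper complex. No ring is closed; two aryl–C(sp3) bonds are formed. Each stereocentre is set by the catalyst, whose tert-butyl groups leave one face of the chelated arene open to the (E)-allyl unit, so with the proper ligand enantiomer the fixed alkene geometry and the chair arrangement should translate into the S configuration at both methines, and the minor pathway is diverted largely into the meso diastereomer, which should be separable. The step needs ortho regioselectivity, concerted [3,3] transfer instead of ionisation, and face selectivity: the acyl group blocks C-1 and supplies the chelate, the benzyloxy group at C-4 has no carbonyl partner for chelation, and a non-coordinating solvent at low temperature keeps the allyl fragment bound during transfer.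

Step 5
Reactants: 8 1-{4-(benzyloxy)-2,6-dihydroxy-3,5-bis[(3S)-4-methylpent-1-en-3-yl]phenyl}-2-methylpropan-1-one; 2 benzyl bromide
Product: 9 1-{2,4,6-tris(benzyloxy)-3,5-bis[(3S)-4-methylpent-1-en-3-yl]phenyl}-2-methylpropan-1-one
Conditions: BnBr (3 equiv), K2CO3 (4 equiv), Bu4NI (10 mol %), DMF, 60 °C
Reagents that add atoms: benzyl bromide (2), BrCc1ccccc1
Why: Williamson benzylation of the two hydrogen-bonded, flanked phenols, pushed by heat and iodide catalysis; carbonate cannot deprotonate the methines or move the vinyl double bonds, so both stereocentres are untouched, and the phenols are masked for the borane, oxidant and enolate steps ahead.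

Step 6
Reactants: 9 1-{2,4,6-tris(benzyloxy)-3,5-bis[(3S)-4-methylpent-1-en-3-yl]phenyl}-2-methylpropan-1-one
Product: 11 1-{2,4,6-tris(benzyloxy)-3,5-bis[(3R)-1-hydroxy-4-methylpentan-3-yl]phenyl}-2-methylpropan-1-one, via bis(alkylborane) 10 (not isolated)
Conditions: 9-borabicyclo[3.3.1]nonane (9-BBN, 3 equiv), THF, 0 °C to rt; then 3 M NaOH, 30% H2O2, 0 °C to rt
Reagents that add atoms: hydrogen peroxide, OO
Why: Hydroboration–oxidation: the bulky dialkylborane adds boron to the terminal carbon of each vinyl group and alkaline peroxide replaces boron by hydroxyl, while the twisted, doubly ortho-substituted isopropyl aryl ketone is too hindered to be reduced by 9-BBN at room temperature and the neighbouring stereocentres are not involved.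

Step 7
Reactants: 11 1-{2,4,6-tris(benzyloxy)-3,5-bis[(3R)-1-hydroxy-4-methylpentan-3-yl]phenyl}-2-methylpropan-1-one
Product: 13 (3R,3'R)-3,3'-[2,4,6-tris(benzyloxy)-5-(2-methylpropanoyl)-1,3-phenylene]bis(4-methylpentanoic acid), via dialdehyde 12 (not isolated)
Conditions: 2,2,6,6-tetramethylpiperidin-1-oxyl (20 mol %), PhI(OAc)2 (5 equiv), MeCN/H2O (1:1), rt
Reagents that add atoms: water, O
Why: Oxoammonium (TEMPO) oxidation with PhI(OAc)2 as terminal oxidant takes each primary alcohol through the aldehyde and its hydrate to the carboxylic acid under near-neutral conditions that spare the benzyl ethers, the fully substituted arene and the β-stereocentres.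

Step 8
Reactants: 13 (3R,3'R)-3,3'-[2,4,6-tris(benzyloxy)-5-(2-methylpropanoyl)-1,3-phenylene]bis(4-methylpentanoic acid); 14 methyl 2,2,4-trimethyl-3-oxopentanoate
Product: 16 dimethyl (7R,7'R)-7,7'-[2,4,6-tris(benzyloxy)-5-(2-methylpropanoyl)-1,3-phenylene]bis(2,2,4,4,8-pentamethyl-3,5-dioxononanoate), via bis(acid chloride) 15 (not isolated)
Conditions: (COCl)2 (3 equiv), N,N-dimethylformamide (cat.), CH2Cl2, 0 °C to rt, evaporate; then add to 14 (5 equiv)/LiN(iPr)2 (4.8 equiv), THF, −78 °C; AcOH, −78 °C
Reagents that add atoms: methyl 2,2,4-trimethyl-3-oxopentanoate (14), CC(C)C(=O)C(C)(C)C(=O)OC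
Why: Acid chloride formation followed by C-acylation (crossed Claisen-type acylation) of the lithium enolate formed at the only enolisable carbon of 14, the connection by which acetyl chloride is turned into the open-chain precursor of syncarpic acid; two equivalents of enolate per acyl chloride are used because the diketone product is more acidic than 14.

Step 9
Reactants: 16 dimethyl (7R,7'R)-7,7'-[2,4,6-tris(benzyloxy)-5-(2-methylpropanoyl)-1,3-phenylene]bis(2,2,4,4,8-pentamethyl-3,5-dioxononanoate)
Product: 17 tri-O-benzylmyrtucommulone A, 2,2'-{[2,4,6-tris(benzyloxy)-5-(2-methylpropanoyl)-1,3-phenylene]bis[(1R)-2-methylpropane-1,1-diyl]}bis(3-hydroxy-4,4,6,6-tetramethylcyclohex-2-ene-1,5-dione)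
Conditions: KN(SiMe3)2 (5 equiv), THF, −78 °C to 0 °C; then 1 M HCl
Reagents that add atoms: none
Why: Dieckmann condensation: the potassium enolate at the only α-CH2 of each arm attacks the terminal methyl ester in a six-membered closure helped by the two gem-dimethyl groups, and deprotonation of the cyclic β-triketone makes it irreversible; excess amide base keeps all substrate as enolate so that liberated methoxide cannot cleave it, and the stereocentre, β to the enolate carbonyl, is not deprotonated.

Step 10
Reactants: 17 tri-O-benzylmyrtucommulone A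
Product: 18 myrtucommulone A, 2,2'-{[2,4,6-trihydroxy-5-(2-methylpropanoyl)-1,3-phenylene]bis[(1R)-2-methylpropane-1,1-diyl]}bis(3-hydroxy-4,4,6,6-tetramethylcyclohex-2-ene-1,5-dione)
Conditions: H2 (1 atm), 10% Pd/C, EtOAc, rt
Reagents that add atoms: none
Why: Catalytic hydrogenolysis cleaves the three aryl benzyl ethers under neutral conditions that leave the tetrasubstituted enol double bonds and the hydrogen-bonded aryl ketone alone and supply no acid or base that could epimerise the methines by retro-Michael fragmentation.

**Compound list**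

1 | phloroisobutyrophenone, 2-methyl-1-(2,4,6-trihydroxyphenyl)propan-1-one | CC(C)C(=O)c1c(O)cc(O)cc1O | starting material
2 | benzyl bromide | BrCc1ccccc1 | starting material
3 | 1-[4-(benzyloxy)-2,6-dihydroxyphenyl]-2-methylpropan-1-one | CC(C)C(=O)c1c(O)cc(OCc2ccccc2)cc1O | intermediate
4 | (E)-4-methylpent-2-enoic acid | CC(C)/C=C/C(=O)O | starting material
5 | (E)-4-methylpent-2-en-1-ol | CC(C)/C=C/CO | intermediate
6 | 1-{4-(benzyloxy)-2,6-bis[(E)-4-methylpent-2-enyloxy]phenyl}-2-methylpropan-1-one | CC(C)C(=O)c1c(OC/C=C/C(C)C)cc(OCc2ccccc2)cc1OC/C=C/C(C)C | intermediate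
7 | 1-{4-(benzyloxy)-2-hydroxy-6-[(E)-4-methylpent-2-enyloxy]-3-[(3S)-4-methylpent-1-en-3-yl]phenyl}-2-methylpropan-1-one | CC(C)C(=O)c1c(O)c([C@H](C=C)C(C)C)c(OCc2ccccc2)cc1OC/C=C/C(C)C | intermediate (not isolated)
8 | 1-{4-(benzyloxy)-2,6-dihydroxy-3,5-bis[(3S)-4-methylpent-1-en-3-yl]phenyl}-2-methylpropan-1-one | CC(C)C(=O)c1c(O)c([C@H](C=C)C(C)C)c(OCc2ccccc2)c([C@H](C=C)C(C)C)c1O | intermediate
9 | 1-{2,4,6-tris(benzyloxy)-3,5-bis[(3S)-4-methylpent-1-en-3-yl]phenyl}-2-methylpropan-1-one | CC(C)C(=O)c1c(OCc2ccccc2)c([C@H](C=C)C(C)C)c(OCc2ccccc2)c([C@H](C=C)C(C)C)c1OCc1ccccc1 | intermediate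
10 | 1-{2,4,6-tris(benzyloxy)-3,5-bis[(3R)-1-(9-borabicyclo[3.3.1]nonan-9-yl)-4-methylpentan-3-yl]phenyl}-2-methylpropan-1-one | CC(C)C(=O)c1c(OCc2ccccc2)c([C@H](CCB2C3CCCC2CCC3)C(C)C)c(OCc2ccccc2)c([C@H](CCB2C3CCCC2CCC3)C(C)C)c1OCc1ccccc1 | intermediate (not isolated)
11 | 1-{2,4,6-tris(benzyloxy)-3,5-bis[(3R)-1-hydroxy-4-methylpentan-3-yl]phenyl}-2-methylpropan-1-one | CC(C)C(=O)c1c(OCc2ccccc2)c([C@H](CCO)C(C)C)c(OCc2ccccc2)c([C@H](CCO)C(C)C)c1OCc1ccccc1 | intermediate
12 | (3R,3'R)-3,3'-[2,4,6-tris(benzyloxy)-5-(2-methylpropanoyl)-1,3-phenylene]bis(4-methylpentanal) | CC(C)C(=O)c1c(OCc2ccccc2)c([C@H](CC=O)C(C)C)c(OCc2ccccc2)c([C@H](CC=O)C(C)C)c1OCc1ccccc1 | intermediate (not isolated)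
13 | (3R,3'R)-3,3'-[2,4,6-tris(benzyloxy)-5-(2-methylpropanoyl)-1,3-phenylene]bis(4-methylpentanoic acid) | CC(C)C(=O)c1c(OCc2ccccc2)c([C@H](CC(=O)O)C(C)C)c(OCc2ccccc2)c([C@H](CC(=O)O)C(C)C)c1OCc1ccccc1 | intermediate
14 | methyl 2,2,4-trimethyl-3-oxopentanoate | CC(C)C(=O)C(C)(C)C(=O)OC | starting material
15 | (3R,3'R)-3,3'-[2,4,6-tris(benzyloxy)-5-(2-methylpropanoyl)-1,3-phenylene]bis(4-methylpentanoyl chloride) | CC(C)C(=O)c1c(OCc2ccccc2)c([C@H](CC(=O)Cl)C(C)C)c(OCc2ccccc2)c([C@H](CC(=O)Cl)C(C)C)c1OCc1ccccc1 | intermediate (not isolated)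
16 | dimethyl (7R,7'R)-7,7'-[2,4,6-tris(benzyloxy)-5-(2-methylpropanoyl)-1,3-phenylene]bis(2,2,4,4,8-pentamethyl-3,5-dioxononanoate) | CC(C)C(=O)c1c(OCc2ccccc2)c([C@H](CC(=O)C(C)(C)C(=O)C(C)(C)C(=O)OC)C(C)C)c(OCc2ccccc2)c([C@H](CC(=O)C(C)(C)C(=O)C(C)(C)C(=O)OC)C(C)C)c1OCc1ccccc1 | intermediate
17 | tri-O-benzylmyrtucommulone A, (R,R) at the two methines, enol form drawn | CC(C)C(=O)c1c(OCc2ccccc2)c([C@H](C2=C(O)C(C)(C)C(=O)C(C)(C)C2=O)C(C)C)c(OCc2ccccc2)c([C@H](C2=C(O)C(C)(C)C(=O)C(C)(C)C2=O)C(C)C)c1OCc1ccccc1 | intermediate
18 | myrtucommulone A, (R,R) at the two methines, enol form drawn | CC(C)C(=O)c1c(O)c([C@H](C2=C(O)C(C)(C)C(=O)C(C)(C)C2=O)C(C)C)c(O)c([C@H](C2=C(O)C(C)(C)C(=O)C(C)(C)C2=O)C(C)C)c1O | target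

**Step count and risks**

Total step count: 10. Longest linear sequence: 9 steps (from 1 through steps 1 and 3 to 10); step 2 supplies the side-chain alcohol.

Steps most likely to fail:

1. Step 4. The hydroxy ketone formed after the first shift may hold the copper catalyst and stall turnover before the second shift. Heterolysis of the activated ether may erode face selectivity or lead to 1,3-transfer of the allyl group. The Lewis acid may also induce ring closure of a new ortho-allyl phenol onto its own double bond. The fallback replaces catalyst control by chirality transfer from the substrate; it sets out from 3 and comes back at 8. Compound 3 is etherified twice under Mitsunobu conditions, with inversion, by (2S,3E)-5-methylhex-3-en-2-ol F1. F1 is obtained by borane reduction of commercial (E)-5-methylhex-3-en-2-one with the (R)-B-methyl oxazaborolidine derived from diphenylprolinol (CBS catalyst). The product is 1-{4-(benzyloxy)-2,6-bis[(2R,3E)-5-methylhex-3-en-2-yloxy]phenyl}-2-methylpropan-1-one F2. Aromatic Claisen rearrangement of F2 (Eu(fod)3 in CHCl3 at 50 °C, or heat alone) passes the carbinol configuration on to the ring-bound carbon through the chair transition state with the methyl group equatorial. It should give 1-{4-(benzyloxy)-2,6-dihydroxy-3,5-bis[(3S,4E)-2-methylhex-4-en-3-yl]phenyl}-2-methylpropan-1-one F3. Ethenolysis of F3 (ethylene, second-generation Hoveyda–Grubbs catalyst, CH2Cl2) trims each propenyl group to vinyl and rejoins the route at 8.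

2. Step 8. The crowded tetrasubstituted enolate may be acylated on oxygen, the acid chloride may be deprotonated to a ketene, or a neighbouring benzyl ether oxygen may attack the acyl chloride with loss of benzyl. The fallback replaces acylation by an aldol addition and oxidation; it sets out from 11 and comes back at 16. The diol 11 is oxidised with Dess–Martin periodinane to the dialdehyde 12, here isolated. Aldol addition of the lithium enolate of 14 (LiN(iPr)2, THF, −78 °C) to 12 should give dimethyl (7R,7'R)-7,7'-[2,4,6-tris(benzyloxy)-5-(2-methylpropanoyl)-1,3-phenylene]bis(5-hydroxy-2,2,4,4,8-pentamethyl-3-oxononanoate) F4 as a mixture of carbinol epimers. A second Dess–Martin oxidation removes the new carbinol centres and delivers 16.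

3. Step 3. The reaction may stall after the first etherification because the remaining phenol is hydrogen-bonded to the ketone, and the alcohol may be consumed by alkylation of the reduced azo reagent. The fallback replaces alcohol activation by a Williamson reaction with a preformed halide; it sets out from 5 and 3 and comes back at 6. Alcohol 5 is converted with PBr3 (Et2O, 0 °C) into (E)-1-bromo-4-methylpent-2-ene F5, and 3 is alkylated twice with F5 (Cs2CO3, DMF, 40 °C) to give 6.

Further compounds
F1 | step 4 | (2S,3E)-5-methylhex-3-en-2-ol | C[C@H](O)/C=C/C(C)C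
F2 | step 4 | 1-{4-(benzyloxy)-2,6-bis[(2R,3E)-5-methylhex-3-en-2-yloxy]phenyl}-2-methylpropan-1-one | CC(C)C(=O)c1c(O[C@H](C)/C=C/C(C)C)cc(OCc2ccccc2)cc1O[C@H](C)/C=C/C(C)C
F3 | step 4 | 1-{4-(benzyloxy)-2,6-dihydroxy-3,5-bis[(3S,4E)-2-methylhex-4-en-3-yl]phenyl}-2-methylpropan-1-one | CC(C)C(=O)c1c(O)c([C@H](/C=C/C)C(C)C)c(OCc2ccccc2)c([C@H](/C=C/C)C(C)C)c1O
F4 | step 8 | dimethyl (7R,7'R)-7,7'-[2,4,6-tris(benzyloxy)-5-(2-methylpropanoyl)-1,3-phenylene]bis(5-hydroxy-2,2,4,4,8-pentamethyl-3-oxononanoate), mixture of carbinol epimers | CC(C)C(=O)c1c(OCc2ccccc2)c([C@H](CC(O)C(C)(C)C(=O)C(C)(C)C(=O)OC)C(C)C)c(OCc2ccccc2)c([C@H](CC(O)C(C)(C)C(=O)C(C)(C)C(=O)OC)C(C)C)c1OCc1ccccc1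
F5 | step 3 | (E)-1-bromo-4-methylpent-2-ene | CC(C)/C=C/CBr
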